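**Retrosynthetic overview**

1. Endgame: the two phenols are freed last from benzyl ethers, both CH2OH groups come from esters, and the C2–H and C3–H of the tetrahydrofuran come from an OH-directed cis-hydrogenation of a 4-hydroxy-4,5-dihydrofuran-3-carboxylate.
2. Key disconnection: that dihydrofuran is cut at C3–C4 and at C5–O into an ethyl aroylacetate (carrying the finished dihydrobenzofuran) and a 1-aryl-3-chloropropan-2-one, joined in one interrupted Feist–Benary annulation (aldol, then O-alkylation).
3. Enabling feature: in the tetrahydrofuran ring, C4 is a tertiary carbinol bonded directly to the ring OCH2 carbon C5 (a masked α-chloromethyl ketone); C3 carries a carboxyl-level carbon and its neighbour C2 carries the ring oxygen and an aryl group (a masked β-keto ester whose enol oxygen becomes the ring oxygen).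
4. The cis-2-aryl-3-(hydroxymethyl)-2,3-dihydrobenzofuran comes from a cis- and enantioselective rhodium carbene C–H insertion of an aryldiazoacetate built on 5-iodovanillin, whose formyl group later becomes the β-keto ester.
5. Ring order: dihydrobenzofuran ring (step 4), then the oxygen five-membered ring of the lignan core (step 11), saturated in step 12.

Key step: step 11

Remark on the target: read from the SMILES, the tetrahydrofuran carries aryl, hydroxymethyl and benzyl all cis with the tertiary OH trans to them (3S,4R,5R as an oxolan-3-ol), and the dihydrobenzofuran is cis (2R,3R).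

Assumption: the catalyst enantiomer named in step 4 is the one expected, by analogy with the closest substrates, to give the configurations drawn; the mirror-image catalyst would be taken if a trial showed the opposite sense. The sense of induction in step 11 is to be assigned by trial.

**Route**

Step 1
Reactants: 1 5-iodovanillin (4-hydroxy-3-iodo-5-methoxybenzaldehyde); 2 4-(benzyloxy)-3-methoxybenzyl alcohol
Product: 3 4-{[4-(benzyloxy)-3-methoxybenzyl]oxy}-3-iodo-5-methoxybenzaldehyde
Conditions: PPh3, DIAD, THF, 0 °C → rt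
Reagents that add atoms: none
Why: Mitsunobu etherification, in which the acidic phenol of 1 is alkylated by the alkoxyphosphonium form of the primary benzylic alcohol 2 under neutral conditions that leave the aldehyde and the aryl iodide untouched.

Step 2
Reactants: 3 4-{[4-(benzyloxy)-3-methoxybenzyl]oxy}-3-iodo-5-methoxybenzaldehyde
Product: 4 2-(4-{[4-(benzyloxy)-3-methoxybenzyl]oxy}-3-iodo-5-methoxyphenyl)-1,3-dioxolane
Conditions: TMSOCH2CH2OTMS, TMSOTf (5 mol %), CH2Cl2, −78 → −20 °C; pyridine quench
Reagents that add atoms: 1,2-bis(trimethylsilyloxy)ethane, C[Si](C)(C)OCCO[Si](C)(C)C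
Why: Noyori acetalization at low temperature masks the aldehyde (which would be reduced in step 5 and could trap the carbene of step 4) without cleaving the acid-sensitive alkoxybenzyl aryl ether.

Step 3
Reactants: 4 2-(4-{[4-(benzyloxy)-3-methoxybenzyl]oxy}-3-iodo-5-methoxyphenyl)-1,3-dioxolane
Product: 5 ethyl 2-[2-{[4-(benzyloxy)-3-methoxybenzyl]oxy}-5-(1,3-dioxolan-2-yl)-3-methoxyphenyl]-2-diazoacetate
Conditions: N2CHCO2Et, Pd(PPh3)4 (5 mol %), Et3N, n-Bu4NBr, MeCN, rt
Reagents that add atoms: ethyl diazoacetate, CCOC(=O)C=[N+]=[N-]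
Why: Palladium-catalysed cross-coupling of an aryl iodide with an acceptor diazo compound, in which oxidative addition of zerovalent palladium to the C–I bond and base-assisted coupling at the diazo carbon retain the diazo group and give the aryldiazoacetate directly.

Step 4
Reactants: 5 ethyl 2-[2-{[4-(benzyloxy)-3-methoxybenzyl]oxy}-5-(1,3-dioxolan-2-yl)-3-methoxyphenyl]-2-diazoacetate
Product: 6 ethyl (2R,3S)-2-[4-(benzyloxy)-3-methoxyphenyl]-5-(1,3-dioxolan-2-yl)-7-methoxy-2,3-dihydro-1-benzofuran-3-carboxylate (cis)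
Conditions: Rh2(S-PTTL)4 [dirhodium tetrakis(N-phthaloyl-(S)-tert-leucinate)] (2 mol %), toluene, −60 °C
Reagents that add atoms: none
Why: Enantioselective intramolecular 1,5 C–H insertion of the donor/acceptor rhodium carbene into the oxygen- and aryl-activated benzylic C–H bond closes the dihydrofuran ring, the concerted insertion geometry giving the cis 2,3-relationship kinetically and the chiral carboxylate ligands of the (S)-catalyst selecting the C–H bond that leads to 2R,3S, as is known for this catalyst class with 2-(benzyloxy)aryl diazoacetates.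

Step 5
Reactants: 6 ethyl (2R,3S)-2-[4-(benzyloxy)-3-methoxyphenyl]-5-(1,3-dioxolan-2-yl)-7-methoxy-2,3-dihydro-1-benzofuran-3-carboxylate
Product: 7 [(2R,3R)-2-[4-(benzyloxy)-3-methoxyphenyl]-5-(1,3-dioxolan-2-yl)-7-methoxy-2,3-dihydro-1-benzofuran-3-yl]methanol (cis)
Conditions: i-Bu2AlH (3 equiv), CH2Cl2, −78 → −20 °C; aq. potassium sodium tartrate
Reagents that add atoms: none
Why: Hydride reduction of the ester to the primary alcohol at low temperature is faster than enolization, so the kinetically formed cis configuration is retained and C3 is no longer epimerizable afterwards (the descriptor changes from 3S to 3R only through the priority rules).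

Step 6
Reactants: 7 [(2R,3R)-2-[4-(benzyloxy)-3-methoxyphenyl]-5-(1,3-dioxolan-2-yl)-7-methoxy-2,3-dihydro-1-benzofuran-3-yl]methanol
Product: 8 [(2R,3R)-2-[4-(benzyloxy)-3-methoxyphenyl]-5-(1,3-dioxolan-2-yl)-7-methoxy-2,3-dihydro-1-benzofuran-3-yl]methyl acetate
Conditions: Ac2O, pyridine, DMAP (cat.), CH2Cl2, 0 °C → rt
Reagents that add atoms: acetic anhydride, CC(=O)OC(C)=O
Why: Standard acylation blocks the primary alcohol for the Lewis acid and base steps that follow, with a group that the hydride of step 13 removes in the same operation that reduces the second ester.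

Step 7
Reactants: 8 [(2R,3R)-2-[4-(benzyloxy)-3-methoxyphenyl]-5-(1,3-dioxolan-2-yl)-7-methoxy-2,3-dihydro-1-benzofuran-3-yl]methyl acetate
Product: 9 [(2R,3R)-2-[4-(benzyloxy)-3-methoxyphenyl]-5-formyl-7-methoxy-2,3-dihydro-1-benzofuran-3-yl]methyl acetate
Conditions: PPTS (cat.), acetone/H2O 9:1, 40 °C
Reagents that add atoms: water, O
Why: Mild acid-catalysed acetal hydrolysis of the electron-rich aryl dioxolane, under conditions too weak to ionize the benzylic C2–O bond of the dihydrobenzofuran or to cleave the acetate.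

Step 8
Reactants: 9 [(2R,3R)-2-[4-(benzyloxy)-3-methoxyphenyl]-5-formyl-7-methoxy-2,3-dihydro-1-benzofuran-3-yl]methyl acetate
Product: 10 ethyl 3-[(2R,3R)-3-(acetoxymethyl)-2-[4-(benzyloxy)-3-methoxyphenyl]-7-methoxy-2,3-dihydro-1-benzofuran-5-yl]-3-oxopropanoate
Conditions: N2CHCO2Et (2 equiv), SnCl2 (20 mol %), CH2Cl2, rt
Reagents that add atoms: ethyl diazoacetate, CCOC(=O)C=[N+]=[N-]
Why: Roskamp homologation, in which SnCl2-promoted addition of ethyl diazoacetate to the aldehyde followed by 1,2-hydride shift and loss of N2 gives the β-keto ester without base and without touching the acetate.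

Step 9
Reactants: 11 1-(benzyloxy)-4-bromo-2-methoxybenzene; 12 epichlorohydrin (racemic)
Product: 14 1-[4-(benzyloxy)-3-methoxyphenyl]-3-chloropropan-2-ol (racemic), via aryl Grignard reagent 13 (not isolated)
Conditions: Mg, THF, reflux; then 12, CuI (10 mol %), THF, −40 → 0 °C; H2O
Reagents that add atoms: none
Why: Copper-catalysed epoxide opening by the aryl Grignard reagent at the unsubstituted epoxide carbon, which is faster than chloride displacement, gives the chlorohydrin, whose stereocentre is irrelevant because it is oxidized in the next step.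

Step 10
Reactants: 14 1-[4-(benzyloxy)-3-methoxyphenyl]-3-chloropropan-2-ol
Product: 15 1-[4-(benzyloxy)-3-methoxyphenyl]-3-chloropropan-2-one
Conditions: Dess–Martin periodinane, CH2Cl2, rt
Reagents that add atoms: none
Why: Dess–Martin oxidation converts the secondary alcohol into the α-chloromethyl ketone under non-basic conditions, so that neither epoxide formation nor Favorskii chemistry can intervene.

Step 11
Reactants: 10 ethyl 3-[(2R,3R)-3-(acetoxymethyl)-2-[4-(benzyloxy)-3-methoxyphenyl]-7-methoxy-2,3-dihydro-1-benzofuran-5-yl]-3-oxopropanoate; 15 1-[4-(benzyloxy)-3-methoxyphenyl]-3-chloropropan-2-one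
Product: 17 ethyl (4S)-2-[(2R,3R)-3-(acetoxymethyl)-2-[4-(benzyloxy)-3-methoxyphenyl]-7-methoxy-2,3-dihydro-1-benzofuran-5-yl]-4-[4-(benzyloxy)-3-methoxybenzyl]-4-hydroxy-4,5-dihydrofuran-3-carboxylate, via aldol chlorohydrin 16 (not isolated)
Conditions: 15 (1.5 equiv), squaramide from 9-amino(9-deoxy)epi-quinine or 9-amino(9-deoxy)epi-quinidine and 3,5-bis(trifluoromethyl)aniline (10 mol %; the pseudoenantiomer that delivers 4S), 1,8-bis(dimethylamino)naphthalene (1.1 equiv), THF, −40 → 0 °C
Reagents that add atoms: none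
Why: Proposed new method: an enantioselective interrupted Feist–Benary annulation, in which the catalyst's quinuclidine (with Proton Sponge as the stoichiometric HCl acceptor) forms the hydrogen-bonded ammonium enolate of β-keto ester 10 while its squaramide NH groups bind the carbonyl oxygen and the adjacent C–Cl dipole of 15, the enolate carbon adds to the ketone (aldol, new C3–C4 bond, adduct 16) and the oxygen of the aryl-ketone-derived enol then displaces chloride (new C5–O bond). The closest known reaction types are the cinchona-catalysed asymmetric interrupted Feist–Benary reactions of 1,3-dicarbonyl compounds with bromopyruvates and α-tosyloxyacetophenones and the classical base-mediated reaction of β-keto esters with chloroacetone-type ketones; catalyst-controlled face selection on a non-activated α-chloromethyl benzyl ketone is the unproven part. The only ring formed, the 4,5-dihydrofuran, is closed by a 5-exo-tet SN2 O-alkylation that follows the intermolecular aldol addition. The only new stereocentre that survives, C4 (S), is set in the aldol event by the catalyst, which must present the Si face of the ketone (priorities O > CH2Cl > CH2Ar) to the enolate, the stereocentres of the dihydrobenzofuran in 10 being too remote to help or hinder, and the C3 stereocentre of 16 disappears when the enol ether forms. The step needs carbonyl addition instead of SN2 C-alkylation at CH2Cl, ring closure through the enol oxygen instead of epoxide formation from the tertiary alcohol, and no dehydration to the furan; the inductively activated carbonyl group of the α-chloro ketone, the modest leaving-group ability of chloride, a base too weak to deprotonate the tertiary alcohol and the absence of acid should secure these.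

Step 12
Reactants: 17 ethyl (4S)-2-[(2R,3R)-3-(acetoxymethyl)-2-[4-(benzyloxy)-3-methoxyphenyl]-7-methoxy-2,3-dihydro-1-benzofuran-5-yl]-4-[4-(benzyloxy)-3-methoxybenzyl]-4-hydroxy-4,5-dihydrofuran-3-carboxylate
Product: 18 ethyl (2R,3R,4S)-2-[(2R,3R)-3-(acetoxymethyl)-2-[4-(benzyloxy)-3-methoxyphenyl]-7-methoxy-2,3-dihydro-1-benzofuran-5-yl]-4-[4-(benzyloxy)-3-methoxybenzyl]-4-hydroxytetrahydrofuran-3-carboxylate
Conditions: [Ir(cod)(PCy3)(py)]PF6 (10 mol %), H2 (1–10 bar), CH2Cl2, rt
Reagents that add atoms: none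
Why: Hydroxyl-directed homogeneous hydrogenation, in which the cationic iridium catalyst binds the tertiary C4–OH and delivers both hydrogens to the tetrasubstituted C2=C3 bond from the OH face, setting C2 (R) and C3 (R) cis to each other with aryl and ester on the face of the benzyl group, while benzyl ethers and benzylic C–O bonds are not hydrogenolysed by this catalyst.

Step 13
Reactants: 18 ethyl (2R,3R,4S)-2-[(2R,3R)-3-(acetoxymethyl)-2-[4-(benzyloxy)-3-methoxyphenyl]-7-methoxy-2,3-dihydro-1-benzofuran-5-yl]-4-[4-(benzyloxy)-3-methoxybenzyl]-4-hydroxytetrahydrofuran-3-carboxylate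
Product: 19 (3S,4R,5R)-3-[4-(benzyloxy)-3-methoxybenzyl]-5-[(2R,3R)-2-[4-(benzyloxy)-3-methoxyphenyl]-3-(hydroxymethyl)-7-methoxy-2,3-dihydro-1-benzofuran-5-yl]-4-(hydroxymethyl)tetrahydrofuran-3-ol
Conditions: i-Bu2AlH (7 equiv), CH2Cl2, −78 → −20 °C; aq. potassium sodium tartrate
Reagents that add atoms: none
Why: Hydride reduction of the ethyl ester to the primary alcohol, with reductive cleavage of the acetate by the same reagent, is run cold so that reduction outruns epimerization at C3 and retro-aldol cleavage of the aluminium β-alkoxide.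

Step 14
Reactants: 19 (3S,4R,5R)-3-[4-(benzyloxy)-3-methoxybenzyl]-5-[(2R,3R)-2-[4-(benzyloxy)-3-methoxyphenyl]-3-(hydroxymethyl)-7-methoxy-2,3-dihydro-1-benzofuran-5-yl]-4-(hydroxymethyl)tetrahydrofuran-3-ol
Product: 20 (3S,4R,5R)-3-(4-hydroxy-3-methoxybenzyl)-5-[(2R,3R)-2-(4-hydroxy-3-methoxyphenyl)-3-(hydroxymethyl)-7-methoxy-2,3-dihydro-1-benzofuran-5-yl]-4-(hydroxymethyl)tetrahydrofuran-3-ol (CNP0284796.1)
Conditions: H2 (1 atm), 10 % Pd/C, EtOAc/MeOH, rt, stopped at consumption of 19
Reagents that add atoms: none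
Why: Catalytic hydrogenolysis of the two phenolic benzyl ethers under neutral conditions, which should be much faster than cleavage of the benzylic C–O bonds of the 2-aryltetrahydrofuran and dihydrobenzofuran rings, so no stereocentre is touched.

**Compound list**

1 | 5-iodovanillin (4-hydroxy-3-iodo-5-methoxybenzaldehyde) | O=Cc1cc(I)c(O)c(OC)c1 | starting material
2 | 4-(benzyloxy)-3-methoxybenzyl alcohol | OCc1ccc(OCc2ccccc2)c(OC)c1 | starting material
3 | 4-{[4-(benzyloxy)-3-methoxybenzyl]oxy}-3-iodo-5-methoxybenzaldehyde | O=Cc1cc(I)c(OCc2ccc(OCc3ccccc3)c(OC)c2)c(OC)c1 | intermediate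
4 | 2-(4-{[4-(benzyloxy)-3-methoxybenzyl]oxy}-3-iodo-5-methoxyphenyl)-1,3-dioxolane | Ic1cc(C2OCCO2)cc(OC)c1OCc1ccc(OCc2ccccc2)c(OC)c1 | intermediate
5 | ethyl 2-[2-{[4-(benzyloxy)-3-methoxybenzyl]oxy}-5-(1,3-dioxolan-2-yl)-3-methoxyphenyl]-2-diazoacetate | CCOC(=O)C(=[N+]=[N-])c1cc(C2OCCO2)cc(OC)c1OCc1ccc(OCc2ccccc2)c(OC)c1 | intermediate
6 | ethyl (2R,3S)-2-[4-(benzyloxy)-3-methoxyphenyl]-5-(1,3-dioxolan-2-yl)-7-methoxy-2,3-dihydro-1-benzofuran-3-carboxylate (cis) | O1CCOC1c1cc(OC)c2c(c1)[C@H](C(=O)OCC)[C@H](c1ccc(OCc3ccccc3)c(OC)c1)O2 | intermediate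
7 | [(2R,3R)-2-[4-(benzyloxy)-3-methoxyphenyl]-5-(1,3-dioxolan-2-yl)-7-methoxy-2,3-dihydro-1-benzofuran-3-yl]methanol (cis) | O1CCOC1c1cc(OC)c2c(c1)[C@H](CO)[C@H](c1ccc(OCc3ccccc3)c(OC)c1)O2 | intermediate
8 | [(2R,3R)-2-[4-(benzyloxy)-3-methoxyphenyl]-5-(1,3-dioxolan-2-yl)-7-methoxy-2,3-dihydro-1-benzofuran-3-yl]methyl acetate | O1CCOC1c1cc(OC)c2c(c1)[C@H](COC(C)=O)[C@H](c1ccc(OCc3ccccc3)c(OC)c1)O2 | intermediate
9 | [(2R,3R)-2-[4-(benzyloxy)-3-methoxyphenyl]-5-formyl-7-methoxy-2,3-dihydro-1-benzofuran-3-yl]methyl acetate | O=Cc1cc(OC)c2c(c1)[C@H](COC(C)=O)[C@H](c1ccc(OCc3ccccc3)c(OC)c1)O2 | intermediate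
10 | ethyl 3-[(2R,3R)-3-(acetoxymethyl)-2-[4-(benzyloxy)-3-methoxyphenyl]-7-methoxy-2,3-dihydro-1-benzofuran-5-yl]-3-oxopropanoate | CCOC(=O)CC(=O)c1cc(OC)c2c(c1)[C@H](COC(C)=O)[C@H](c1ccc(OCc3ccccc3)c(OC)c1)O2 | intermediate
11 | 1-(benzyloxy)-4-bromo-2-methoxybenzene | COc1cc(Br)ccc1OCc1ccccc1 | starting material
12 | epichlorohydrin (racemic) | ClCC1CO1 | starting material
13 | [4-(benzyloxy)-3-methoxyphenyl]magnesium bromide | COc1cc([Mg]Br)ccc1OCc1ccccc1 | intermediate (not isolated)
14 | 1-[4-(benzyloxy)-3-methoxyphenyl]-3-chloropropan-2-ol (racemic) | COc1cc(CC(O)CCl)ccc1OCc1ccccc1 | intermediate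
15 | 1-[4-(benzyloxy)-3-methoxyphenyl]-3-chloropropan-2-one | COc1cc(CC(=O)CCl)ccc1OCc1ccccc1 | intermediate
16 | ethyl (3S)-2-{[(2R,3R)-3-(acetoxymethyl)-2-[4-(benzyloxy)-3-methoxyphenyl]-7-methoxy-2,3-dihydro-1-benzofuran-5-yl]carbonyl}-4-[4-(benzyloxy)-3-methoxyphenyl]-3-(chloromethyl)-3-hydroxybutanoate (C2 not defined) | COc1cc(C[C@@](O)(CCl)C(C(=O)OCC)C(=O)c2cc(OC)c3c(c2)[C@H](COC(C)=O)[C@H](c2ccc(OCc4ccccc4)c(OC)c2)O3)ccc1OCc1ccccc1 | intermediate (not isolated)
17 | ethyl (4S)-2-[(2R,3R)-3-(acetoxymethyl)-2-[4-(benzyloxy)-3-methoxyphenyl]-7-methoxy-2,3-dihydro-1-benzofuran-5-yl]-4-[4-(benzyloxy)-3-methoxybenzyl]-4-hydroxy-4,5-dihydrofuran-3-carboxylate | COc1cc(C[C@@]2(O)COC(c3cc(OC)c4c(c3)[C@H](COC(C)=O)[C@H](c3ccc(OCc5ccccc5)c(OC)c3)O4)=C2C(=O)OCC)ccc1OCc1ccccc1 | intermediate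
18 | ethyl (2R,3R,4S)-2-[(2R,3R)-3-(acetoxymethyl)-2-[4-(benzyloxy)-3-methoxyphenyl]-7-methoxy-2,3-dihydro-1-benzofuran-5-yl]-4-[4-(benzyloxy)-3-methoxybenzyl]-4-hydroxytetrahydrofuran-3-carboxylate | COc1cc(C[C@@]2(O)CO[C@@H](c3cc(OC)c4c(c3)[C@H](COC(C)=O)[C@H](c3ccc(OCc5ccccc5)c(OC)c3)O4)[C@H]2C(=O)OCC)ccc1OCc1ccccc1 | intermediate
19 | (3S,4R,5R)-3-[4-(benzyloxy)-3-methoxybenzyl]-5-[(2R,3R)-2-[4-(benzyloxy)-3-methoxyphenyl]-3-(hydroxymethyl)-7-methoxy-2,3-dihydro-1-benzofuran-5-yl]-4-(hydroxymethyl)tetrahydrofuran-3-ol | COc1cc(C[C@@]2(O)CO[C@@H](c3cc(OC)c4c(c3)[C@H](CO)[C@H](c3ccc(OCc5ccccc5)c(OC)c3)O4)[C@H]2CO)ccc1OCc1ccccc1 | intermediate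
20 | (3S,4R,5R)-3-(4-hydroxy-3-methoxybenzyl)-5-[(2R,3R)-2-(4-hydroxy-3-methoxyphenyl)-3-(hydroxymethyl)-7-methoxy-2,3-dihydro-1-benzofuran-5-yl]-4-(hydroxymethyl)tetrahydrofuran-3-ol | COc1cc(C[C@@]2(O)CO[C@@H](c3cc(OC)c4c(c3)[C@H](CO)[C@H](c3ccc(O)c(OC)c3)O4)[C@H]2CO)ccc1O | target

**Step count and risks**

Total step count: 14. Longest linear sequence: 12 steps (steps 1–8, then 11–14); steps 9 and 10 form the two-step side branch to the chloro ketone.

Steps most likely to fail:

Step 11 (proposed new method). The catalyst may discriminate poorly between the CH2Cl and CH2Ar sides of the ketone. Its quinuclidine nitrogen may be quaternized by the chloro ketone. Direct C-alkylation at CH2Cl may compete with the aldol addition, and traces of acid would dehydrate the product to the furan. Fallback with known chemistry, setting out from 10 and 15: the classical base-mediated interrupted Feist–Benary reaction (Et3N, CH2Cl2, 0 °C → rt) is run without chiral catalyst. Because 10 is already enantiopure, it should give 17 together with its C4 epimer, ethyl (4R)-2-[(2R,3R)-3-(acetoxymethyl)-2-[4-(benzyloxy)-3-methoxyphenyl]-7-methoxy-2,3-dihydro-1-benzofuran-5-yl]-4-[4-(benzyloxy)-3-methoxybenzyl]-4-hydroxy-4,5-dihydrofuran-3-carboxylate F1, as diastereomers and not as enantiomers. Stereocontrol is thereby moved from catalysis to chromatographic separation of the two diastereomers, and the route is rejoined at 17.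

Step 12. The tetrasubstituted push–pull double bond may be reduced too slowly. Acidic iridium hydride species may trigger loss of the tertiary hydroxyl group with aromatization to the furan. Face control may erode if the ester carbonyl rather than the hydroxyl group holds the metal. Fallback, setting out from 17 and returning at 18: heterogeneous syn-hydrogenation over 5 % Rh/Al2O3 (H2, 1–4 bar, EtOAc, rt). Here the face is chosen by adsorption of the substrate on the side away from the benzyl group (the side of the hydroxyl group) instead of by coordination to a soluble metal; rhodium rather than palladium is taken to avoid hydrogenolysis of benzyl ethers and benzylic C–O bonds. This fallback makes no new compound (entry F0).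

Step 8. Addition of the diazo ester to the electron-rich formyl group may be sluggish, and the Lewis acid may ionize the benzylic C2–O bond of the cis-dihydrobenzofuran, leading to epimerization or ring opening. Fallback, setting out from 9 and returning at 10: Pinnick oxidation (NaClO2, NaH2PO4, 2-methyl-2-butene, t-BuOH/H2O) should give (2R,3R)-3-(acetoxymethyl)-2-[4-(benzyloxy)-3-methoxyphenyl]-7-methoxy-2,3-dihydro-1-benzofuran-5-carboxylic acid F2. Activation with N,N'-carbonyldiimidazole in THF gives the acyl imidazolide F3, used without isolation. Decarboxylative Claisen condensation with the magnesium enolate of potassium ethyl malonate (MgCl2, Et3N, THF, rt; dilute acid work-up) then gives 10 without any Lewis acid strong enough to ionize the benzylic ether.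

Further compounds
F1 | step 11 | ethyl (4R)-2-[(2R,3R)-3-(acetoxymethyl)-2-[4-(benzyloxy)-3-methoxyphenyl]-7-methoxy-2,3-dihydro-1-benzofuran-5-yl]-4-[4-(benzyloxy)-3-methoxybenzyl]-4-hydroxy-4,5-dihydrofuran-3-carboxylate | COc1cc(C[C@]2(O)COC(c3cc(OC)c4c(c3)[C@H](COC(C)=O)[C@H](c3ccc(OCc5ccccc5)c(OC)c3)O4)=C2C(=O)OCC)ccc1OCc1ccccc1
F2 | step 8 | (2R,3R)-3-(acetoxymethyl)-2-[4-(benzyloxy)-3-methoxyphenyl]-7-methoxy-2,3-dihydro-1-benzofuran-5-carboxylic acid | OC(=O)c1cc(OC)c2c(c1)[C@H](COC(C)=O)[C@H](c1ccc(OCc3ccccc3)c(OC)c1)O2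
F3 | step 8 | [(2R,3R)-2-[4-(benzyloxy)-3-methoxyphenyl]-5-(imidazol-1-ylcarbonyl)-7-methoxy-2,3-dihydro-1-benzofuran-3-yl]methyl acetate | O=C(n1ccnc1)c1cc(OC)c2c(c1)[C@H](COC(C)=O)[C@H](c1ccc(OCc3ccccc3)c(OC)c1)O2
F0 | step 12 | none | none
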